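Assumption: the SMILES is read literally, so H‑5 is cis to the C‑10 methyl (5β‑H, cis‑decalin, 4aR,8aS; the C‑5 epimer of the usual trans‑fused sterebin skeleton). Labdane numbering is used: ring B = C5–C10, side chain C11–C13 plus methyl C16, C17 = methyl on C8.

## Retrosynthetic overview

1. Target 18 ⇒ epoxy enone 17: the C6–OAc bond comes last, by hydroxyl‑directed anti acetolysis of a 6β,7β‑epoxy‑8α‑ol; the enone comes from dehydrogenation of the saturated C13 ketone 16.
2. 16 ⇒ cis‑fused Δ6‑8α‑ol 14: oxygen is put on the β‑face by a dioxirane made from the substrate's own C13 ketone (new step).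
3. 14 ⇒ Δ5‑7‑one 10: reductive 1,3‑transposition of the tosylhydrazone sets 5β‑H (cis ring fusion) and the Δ6 alkene.
4. 10 ⇒ exocyclic alkene 5 ⇒ (−)‑sclareol 1: C7–O by allylic hydroxylation, Δ5 by dehydrogenation, C8–O by reductive α‑hydroxylation; the side chain is cut to the methyl ketone and masked as a dioxolane.
5. Ring order: rings A and B with C9 and C10 come intact from sclareol and no carbocycle is built; the only rings closed are the dioxolane (step 3, removed in step 8) and the oxirane (step 9, opened in step 11).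

## Route

Step 1
Reactants: 1 (−)-sclareol
Product: 3 8α-hydroxy-14,15-dinorlabdan-13-one, via labdane tetraol 2 (not isolated)
Conditions: K2OsO4·2H2O (2 mol%), NaIO4 (4 equiv), 2,6-lutidine, dioxane/H2O, rt
Reagents that add atoms: none
Why: Lemieux–Johnson oxidation, in which OsO4-catalysed dihydroxylation of the only alkene gives 2 and periodate then cleaves its 13,14,15-triol array twice to leave the C13 methyl ketone, with no ring stereocentre touched.

Step 2
Reactants: 3 8α-hydroxy-14,15-dinorlabdan-13-one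
Product: 4 14,15-dinorlabd-8(17)-en-13-one
Conditions: SOCl2, Et3N, CH2Cl2, −78 °C
Reagents that add atoms: none
Why: Dehydration of the equatorial tertiary 8α-alcohol after activation with SOCl2 (E2-type elimination at low temperature) takes a hydrogen of the C17 methyl and gives the exocyclic alkene, the usual kinetic outcome for 8α-hydroxy labdanes and drimanes, so the C8 centre is erased here and rebuilt in step 6.

Step 3
Reactants: 4 14,15-dinorlabd-8(17)-en-13-one
Product: 5 13,13-ethylenedioxy-14,15-dinorlabd-8(17)-ene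
Conditions: ethylene glycol, PPTS (cat.), benzene, reflux (Dean–Stark)
Reagents that add atoms: ethylene glycol, OCCO
Why: Acid-catalysed ketalisation to the 1,3-dioxolane masks the only carbonyl so that the later dehydrogenation and hydrazone chemistry act on ring B alone, and PPTS is too weak an acid to move the exocyclic alkene.

Step 4
Reactants: 5 13,13-ethylenedioxy-14,15-dinorlabd-8(17)-ene
Product: 6 13,13-ethylenedioxy-14,15-dinorlabd-8(17)-en-7α-ol
Conditions: SeO2 (0.3 equiv), tBuOOH (decane), CH2Cl2, 0 °C to rt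
Reagents that add atoms: tert-butyl hydroperoxide, CC(C)(C)OO
Why: Sharpless SeO2/tBuOOH allylic hydroxylation (ene reaction, then 2,3-sigmatropic shift) oxidises the allylic CH2 at C7 in preference to the allylic CH at C9 and returns oxygen suprafacially to the axial 7α position, a configuration that does not matter because C7 is oxidised in step 5.

Step 5
Reactants: 6 13,13-ethylenedioxy-14,15-dinorlabd-8(17)-en-7α-ol
Product: 8 13,13-ethylenedioxy-14,15-dinorlabda-5,8(17)-dien-7-one, via exo-enone ketal 7 (not isolated)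
Conditions: IBX (3.5 equiv), DMSO/fluorobenzene, 25 then 80 °C
Reagents that add atoms: none
Why: IBX first oxidises the allylic alcohol to enone 7 and then, in the Nicolaou-type IBX dehydrogenation, removes H6 and H5 (C6 is the only enolisable position) to give the cross-conjugated dienone, while the ketal prevents the same reaction in the side chain.

Step 6
Reactants: 8 13,13-ethylenedioxy-14,15-dinorlabda-5,8(17)-dien-7-one
Product: 10 13,13-ethylenedioxy-8α-hydroxy-14,15-dinorlabd-5-en-7-one, via 8α-hydroperoxide 9 (not isolated)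
Conditions: Mn(dpm)3 (10 mol%), PhSiH3, O2 (1 atm), iPrOH/CH2Cl2, 0 °C; then P(OEt)3
Reagents that add atoms: dioxygen, O=O
Why: Mukaiyama-type hydrogen-atom-transfer reductive α-hydroxylation of an enone (Magnus conditions), in which the manganese hydride gives H to the unhindered exocyclic CH2 and O2 traps the C8 radical from the α-face, anti to the axial C10 methyl, which sets C8 as 8α-OH/8β-CH3 while the fully substituted C5 end of the other enone is left alone.

Step 7
Reactants: 10 13,13-ethylenedioxy-8α-hydroxy-14,15-dinorlabd-5-en-7-one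
Product: 11 7-(p-toluenesulfonyl)hydrazone of 10
Conditions: TsNHNH2, AcOH (cat.), EtOH, 60 °C
Reagents that add atoms: p-toluenesulfonyl hydrazide, Cc1ccc(cc1)S(=O)(=O)NN
Why: Hydrazone condensation at the only free carbonyl (C7) prepares the reductive transposition and creates no stereocentre.

Step 8
Reactants: 11 7-(p-toluenesulfonyl)hydrazone of 10
Product: 14 8α-hydroxy-14,15-dinor-5β-labd-6-en-13-one, via 7β-allylic diazene 12 (not isolated), via cis-fused alkene ketal 13 (not isolated)
Conditions: catecholborane (3 equiv), CHCl3, 0 °C to rt; NaOAc·3H2O, reflux; then PPTS, acetone/H2O, 50 °C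
Reagents that add atoms: water, O
Why: Kabalka reductive 1,3-transposition, in which hydride adds to C7 from the α-face (the β-face is closed by the axial 8β- and 10β-methyls), loss of sulfinate gives the 7β-diazene 12, and its suprafacial retro-ene loss of N2 hands hydrogen to C5 on the β-face, which sets the cis ring fusion (5β-H) and leaves the Δ6 alkene before mild acid hydrolyses the dioxolane.

Step 9
Reactants: 14 8α-hydroxy-14,15-dinor-5β-labd-6-en-13-one
Product: 16 6β,7β-epoxy-8α-hydroxy-14,15-dinor-5β-labdan-13-one, via side-chain dioxirane 15 (not isolated)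
Conditions: Oxone (2KHSO5·KHSO4·K2SO4), NaHCO3, MeCN/aq. Na2EDTA, 0 °C to rt, 2 mM
Reagents that add atoms: potassium peroxymonosulfate (Oxone), [K+].[O-]S(=O)(=O)OO
Why: Proposed new method: the unactivated C13 methyl ketone of the substrate is turned by KHSO5 into dioxirane 15, which the C9 side chain holds on the β-face, and in the half-chair with that chain axial its peroxidic oxygen reaches C6=C7 through a seven- to eight-membered spiro transition state, so oxygen is transferred intramolecularly to the β-face (7β-O and 6β-O) against the α-preference that the 8α-hydroxyl would give a peracid, while C–H insertion cannot compete because both δ-carbons (C8, C10) are quaternary and intermolecular transfer is suppressed by high dilution; the closest known reaction types are the intramolecular δ-C–H hydroxylation of ketones through dioxiranes generated in situ with Oxone and the Shi-type ketone-catalysed epoxidation.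

Step 10
Reactants: 16 6β,7β-epoxy-8α-hydroxy-14,15-dinor-5β-labdan-13-one
Product: 17 (11E)-6β,7β-epoxy-8α-hydroxy-14,15-dinor-5β-labd-11-en-13-one
Conditions: IBX (2.5 equiv), DMSO/fluorobenzene, 70 °C
Reagents that add atoms: none
Why: IBX dehydrogenation of a ketone can only desaturate the C12–C11 side of the methyl ketone and gives the (E)-enone, and it is placed here because the molecule still has no secondary alcohol and the tertiary alcohol and oxirane are inert to IBX.

Step 11
Reactants: 17 (11E)-6β,7β-epoxy-8α-hydroxy-14,15-dinor-5β-labd-11-en-13-one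
Product: 18 (11E)-6α-acetoxy-7β,8α-dihydroxy-14,15-dinor-5β-labd-11-en-13-one (target)
Conditions: Ti(OiPr)4 (1.5 equiv), AcOH (3 equiv), CH2Cl2, 0 °C to rt
Reagents that add atoms: acetic acid, CC(=O)O
Why: Sharpless-type Ti(OiPr)4-mediated C3-selective opening of a 2,3-epoxy alcohol by a carboxylic acid, in which the titanium alkoxide at O8 delivers acetate to C6 anti to the oxirane oxygen (SN2 inversion, trans-diaxial Fürst–Plattner opening through the half-chair where O8 and the incoming acetate are 1,3-syn-axial) while C7 is neopentylic and deactivated by the adjacent carbinol, so C6 becomes 6α-OAc and the oxygen kept at C7 is the 7β-OH.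

## Compound list

1 | (−)-sclareol, (13R)-labd-14-ene-8α,13-diol | C=C[C@](C)(O)CC[C@H]1[C@](C)(O)CC[C@H]2C(C)(C)CCC[C@@]21C | starting material
2 | labdane-8α,13,14,15-tetraol (C14 epimers, formed in situ) | OCC(O)[C@](C)(O)CC[C@H]1[C@](C)(O)CC[C@H]2C(C)(C)CCC[C@@]21C | intermediate
3 | 8α-hydroxy-14,15-dinorlabdan-13-one | CC(=O)CC[C@H]1[C@](C)(O)CC[C@H]2C(C)(C)CCC[C@@]21C | intermediate
4 | 14,15-dinorlabd-8(17)-en-13-one | CC(=O)CC[C@H]1C(=C)CC[C@H]2C(C)(C)CCC[C@@]21C | intermediate
5 | 13,13-ethylenedioxy-14,15-dinorlabd-8(17)-ene | CC1(CC[C@H]2C(=C)CC[C@H]3C(C)(C)CCC[C@@]32C)OCCO1 | intermediate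
6 | 13,13-ethylenedioxy-14,15-dinorlabd-8(17)-en-7α-ol | CC1(CC[C@H]2C(=C)[C@H](O)C[C@H]3C(C)(C)CCC[C@@]32C)OCCO1 | intermediate
7 | 13,13-ethylenedioxy-14,15-dinorlabd-8(17)-en-7-one (formed in situ) | CC1(CC[C@H]2C(=C)C(=O)C[C@H]3C(C)(C)CCC[C@@]32C)OCCO1 | intermediate
8 | 13,13-ethylenedioxy-14,15-dinorlabda-5,8(17)-dien-7-one | CC1(CC[C@H]2C(=C)C(=O)C=C3C(C)(C)CCC[C@@]32C)OCCO1 | intermediate
9 | 13,13-ethylenedioxy-8α-hydroperoxy-14,15-dinorlabd-5-en-7-one (formed in situ) | CC1(CC[C@H]2[C@](C)(OO)C(=O)C=C3C(C)(C)CCC[C@@]32C)OCCO1 | intermediate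
10 | 13,13-ethylenedioxy-8α-hydroxy-14,15-dinorlabd-5-en-7-one | CC1(CC[C@H]2[C@](C)(O)C(=O)C=C3C(C)(C)CCC[C@@]32C)OCCO1 | intermediate
11 | (7E)-7-(p-toluenesulfonyl)hydrazone of 10 | CC1(CC[C@H]2[C@](C)(O)/C(=N/NS(=O)(=O)c4ccc(C)cc4)C=C3C(C)(C)CCC[C@@]32C)OCCO1 | intermediate
12 | 7β-diazenyl-13,13-ethylenedioxy-14,15-dinorlabd-5-en-8α-ol (formed in situ) | CC1(CC[C@H]2[C@](C)(O)[C@@H](N=N)C=C3C(C)(C)CCC[C@@]32C)OCCO1 | intermediate
13 | 13,13-ethylenedioxy-14,15-dinor-5β-labd-6-en-8α-ol (cis-fused, formed in situ) | CC1(CC[C@H]2[C@](C)(O)C=C[C@@H]3C(C)(C)CCC[C@@]32C)OCCO1 | intermediate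
14 | 8α-hydroxy-14,15-dinor-5β-labd-6-en-13-one | CC(=O)CC[C@H]1[C@](C)(O)C=C[C@@H]2C(C)(C)CCC[C@@]21C | intermediate
15 | C13 dioxirane of 14 (13,13-epidioxy-14,15-dinor-5β-labd-6-en-8α-ol, formed in situ) | CC1(OO1)CC[C@H]2[C@](C)(O)C=C[C@@H]3C(C)(C)CCC[C@@]32C | intermediate
16 | 6β,7β-epoxy-8α-hydroxy-14,15-dinor-5β-labdan-13-one | CC(=O)CC[C@H]1[C@](C)(O)[C@H]3O[C@H]3[C@@H]2C(C)(C)CCC[C@@]21C | intermediate
17 | (11E)-6β,7β-epoxy-8α-hydroxy-14,15-dinor-5β-labd-11-en-13-one | CC(=O)/C=C/[C@H]1[C@](C)(O)[C@H]3O[C@H]3[C@@H]2C(C)(C)CCC[C@@]21C | intermediate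
18 | (11E)-6α-acetoxy-7β,8α-dihydroxy-14,15-dinor-5β-labd-11-en-13-one, i.e. (E)-4-[(1R,2S,3S,4R,4aR,8aS)-4-acetoxy-2,3-dihydroxy-2,5,5,8a-tetramethyldecahydronaphthalen-1-yl]but-3-en-2-one | CC(=O)/C=C/[C@H]1[C@](C)(O)[C@@H](O)[C@H](OC(C)=O)[C@@H]2C(C)(C)CCC[C@@]21C | target

## Step count and risks

Total step count: 11. Longest linear sequence: 11 (fully linear from sclareol).

The three steps most likely to fail:

Step 6 (reductive α-hydroxylation). The face of O2 capture at C8 and competing reduction of the second enone are not certain. The fallback sets out from 6 and returns at 10 with known chemistry. VO(acac)2/tBuOOH epoxidation directed by the 7α-hydroxyl puts oxygen on the α-face of the exocyclic alkene and gives 8α,17-epoxy-13,13-ethylenedioxy-14,15-dinorlabdan-7α-ol F1. LiAlH4 opens the oxirane at the primary C17 to give 13,13-ethylenedioxy-14,15-dinorlabdane-7α,8α-diol F2, which fixes 8α-OH/8β-CH3 by the directed epoxidation. IBX then oxidises the secondary alcohol to 13,13-ethylenedioxy-8α-hydroxy-14,15-dinorlabdan-7-one F3 and, on heating, dehydrogenates it across C5–C6 to 10.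

Step 8 (reductive transposition). Hydrogen must be delivered to C5 between two axial methyl groups, and the diazene could decompose by non-concerted paths. The fallback sets out from 10 and returns at 13, which is hydrolysed to 14 as in step 8. Luche reduction (NaBH4, CeCl3·7H2O; hydride from the α-face) gives 13,13-ethylenedioxy-14,15-dinorlabd-5-ene-7β,8α-diol F4. Hydroxyl-directed hydrogenation with [Ir(cod)(PCy3)(py)]PF6/H2 adds hydrogen syn to the allylic 7β-OH, on the β-face, to give the cis-fused 13,13-ethylenedioxy-14,15-dinor-5β-labdane-7β,8α-diol F5. Dess–Martin oxidation gives 13,13-ethylenedioxy-8α-hydroxy-14,15-dinor-5β-labdan-7-one F6, and TsNHNH2 gives its 7-(p-toluenesulfonyl)hydrazone F7. A Shapiro reaction (LiN(iPr)2, THF, −78 to 0 °C, then water) places the alkene at C6=C7, the only side with α-hydrogens, to give 13.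

Step 9 (the proposed new epoxidation). The unactivated ketone may form its dioxirane slowly, ring-chain tautomerism of 14 may hide the ketone, and intermolecular transfer could erode face selectivity. The fallback uses known chemistry, sets out from 14 and returns at 16. TESOTf/2,6-lutidine at −78 °C gives 8α-triethylsilyloxy-14,15-dinor-5β-labd-6-en-13-one F8. mCPBA/NaHCO3 then epoxidises anti to the bulky allylic silyloxy group (steric control instead of tethered delivery) to give 6β,7β-epoxy-8α-triethylsilyloxy-14,15-dinor-5β-labdan-13-one F9, and Bu4NF removes the silyl group to give 16.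

Further compounds
F1 | step 6 | 8α,17-epoxy-13,13-ethylenedioxy-14,15-dinorlabdan-7α-ol | CC1(CC[C@H]2[C@@]4(CO4)[C@H](O)C[C@H]3C(C)(C)CCC[C@@]32C)OCCO1
F2 | step 6 | 13,13-ethylenedioxy-14,15-dinorlabdane-7α,8α-diol | CC1(CC[C@H]2[C@](C)(O)[C@H](O)C[C@H]3C(C)(C)CCC[C@@]32C)OCCO1
F3 | step 6 | 13,13-ethylenedioxy-8α-hydroxy-14,15-dinorlabdan-7-one | CC1(CC[C@H]2[C@](C)(O)C(=O)C[C@H]3C(C)(C)CCC[C@@]32C)OCCO1
F4 | step 8 | 13,13-ethylenedioxy-14,15-dinorlabd-5-ene-7β,8α-diol | CC1(CC[C@H]2[C@](C)(O)[C@@H](O)C=C3C(C)(C)CCC[C@@]32C)OCCO1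
F5 | step 8 | 13,13-ethylenedioxy-14,15-dinor-5β-labdane-7β,8α-diol | CC1(CC[C@H]2[C@](C)(O)[C@@H](O)C[C@@H]3C(C)(C)CCC[C@@]32C)OCCO1
F6 | step 8 | 13,13-ethylenedioxy-8α-hydroxy-14,15-dinor-5β-labdan-7-one | CC1(CC[C@H]2[C@](C)(O)C(=O)C[C@@H]3C(C)(C)CCC[C@@]32C)OCCO1
F7 | step 8 | 7-(p-toluenesulfonyl)hydrazone of F6 | CC1(CC[C@H]2[C@](C)(O)/C(=N/NS(=O)(=O)c4ccc(C)cc4)C[C@@H]3C(C)(C)CCC[C@@]32C)OCCO1
F8 | step 9 | 8α-triethylsilyloxy-14,15-dinor-5β-labd-6-en-13-one | CC(=O)CC[C@H]1[C@](C)(O[Si](CC)(CC)CC)C=C[C@@H]2C(C)(C)CCC[C@@]21C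
F9 | step 9 | 6β,7β-epoxy-8α-triethylsilyloxy-14,15-dinor-5β-labdan-13-one | CC(=O)CC[C@H]1[C@](C)(O[Si](CC)(CC)CC)[C@H]3O[C@H]3[C@@H]2C(C)(C)CCC[C@@]21C
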